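**Retrosynthetic overview**
1. Target 13 ⇐ tris-silyl ether 12 by a final fluoride desilylation under non-enolising conditions.
2. Ring C is the only ring built: its O1–C2 bond is closed by an enantioselective oxa-Michael reaction of hydroxy enone 10, with catalyst-controlled protonation at C3 (new step). Rings A and B come intact from two benzaldehydes.
3. 10 ⇐ salicylaldehyde 9 + aryl alkyne 7 (rhodium-catalysed hydroacylation, C3–C4 bond).
4. 7 ⇐ aldehyde 6 (one-carbon homologation) ⇐ prenyl ether 4 (Claisen rearrangement, then O-methylation) ⇐ 2,3,4-trihydroxybenzaldehyde 1 + prenyl bromide 2.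
5. 9 ⇐ 2,4-dihydroxybenzaldehyde 8 (selective 4-O-silylation).

Assumption: the single stereocentre is C3 of the chromanone and is (R) as read from the SMILES; TBS = tert-butyldimethylsilyl throughout.

**Step 1**
Reactants: 1 2,3,4-trihydroxybenzaldehyde; 2 1-bromo-3-methylbut-2-ene (prenyl bromide)
Product: 3 2,3-dihydroxy-4-[(3-methylbut-2-en-1-yl)oxy]benzaldehyde
Conditions: NaHCO3 (1.2 equiv), DMF, 40 °C
Reagents that add atoms: none
Why: Williamson etherification under a weak base that ionises only the para-formyl 4-OH (the most acidic phenol; the 2-OH is hydrogen-bonded to the aldehyde), so only O-4 is prenylated.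

**Step 2**
Reactants: 3 2,3-dihydroxy-4-[(3-methylbut-2-en-1-yl)oxy]benzaldehyde
Product: 4 2,3-bis(TBS-oxy)-4-[(3-methylbut-2-en-1-yl)oxy]benzaldehyde
Conditions: TBSCl (2.5 equiv), imidazole, DMF, 25 °C
Reagents that add atoms: tert-butyldimethylsilyl chloride (TBSCl), CC(C)(C)[Si](C)(C)Cl
Why: Imidazole-promoted silyl ether protection of both catechol hydroxyls, chosen so that the last step can be a fluoride deprotection that needs neither base nor strong acid.

**Step 3**
Reactants: 4 2,3-bis(TBS-oxy)-4-[(3-methylbut-2-en-1-yl)oxy]benzaldehyde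
Product: 6 2,3-bis(TBS-oxy)-4-methoxy-5-(2-methylbut-3-en-2-yl)benzaldehyde, via rearranged phenol 5 (not isolated)
Conditions: PhNEt2, 190 °C, 3 h; then 25 °C, MeOH, TMSCHN2
Reagents that add atoms: (trimethylsilyl)diazomethane (TMSCHN2), C[Si](C)(C)C=[N+]=[N-]
Why: Aromatic Claisen rearrangement transfers the allyl unit with inversion to C5, the only free ortho position, which creates the 1,1-dimethylallyl group; the acidic para-formyl phenol 5 is then O-methylated in the same pot under neutral diazoalkane conditions before it can cyclise, rearrange further or exchange silyl groups.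

**Step 4**
Reactants: 6 2,3-bis(TBS-oxy)-4-methoxy-5-(2-methylbut-3-en-2-yl)benzaldehyde
Product: 7 1-ethynyl-2,3-bis(TBS-oxy)-4-methoxy-5-(2-methylbut-3-en-2-yl)benzene
Conditions: (MeO)2P(O)CHN2, KOtBu, THF, −78 → 25 °C
Reagents that add atoms: dimethyl (diazomethyl)phosphonate, COP(=O)(OC)C=[N+]=[N-]
Why: Seyferth–Gilbert homologation (Horner-type olefination to a diazoalkene, loss of N2, 1,2-hydride shift of the alkylidene carbene) turns the aryl aldehyde into the terminal alkyne under aprotic low-temperature conditions that spare the aryl silyl ethers.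

**Step 5**
Reactants: 8 2,4-dihydroxybenzaldehyde
Product: 9 4-(TBS-oxy)-2-hydroxybenzaldehyde
Conditions: TBSCl (1.05 equiv), imidazole, CH2Cl2, 0 °C
Reagents that add atoms: tert-butyldimethylsilyl chloride (TBSCl), CC(C)(C)[Si](C)(C)Cl
Why: Selective silyl ether protection of the unchelated 4-OH; the 2-OH, hydrogen-bonded to the aldehyde, stays free as the directing group for step 6 and the nucleophile for step 7.

**Step 6**
Reactants: 7 1-ethynyl-2,3-bis(TBS-oxy)-4-methoxy-5-(2-methylbut-3-en-2-yl)benzene; 9 4-(TBS-oxy)-2-hydroxybenzaldehyde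
Product: 10 2-[2,3-bis(TBS-oxy)-4-methoxy-5-(2-methylbut-3-en-2-yl)phenyl]-1-[4-(TBS-oxy)-2-hydroxyphenyl]prop-2-en-1-one
Conditions: [RhCl(cod)]2 (2.5 mol %), Fe(C5H4PPh2)2 (dppf, 5 mol %), Na2CO3 (5 mol %), toluene, 80 °C
Reagents that add atoms: none
Why: Chelation-assisted rhodium-catalysed intermolecular alkyne hydroacylation of a salicylaldehyde, in which the phenoxide-bound acyl rhodium hydride adds across the aryl alkyne with hydride going to the terminal carbon and C–C reductive elimination gives the branched 1,1-disubstituted enone with the ortho-OH still free.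

**Step 7**
Reactants: 10 2-[2,3-bis(TBS-oxy)-4-methoxy-5-(2-methylbut-3-en-2-yl)phenyl]-1-[4-(TBS-oxy)-2-hydroxyphenyl]prop-2-en-1-one
Product: 12 (3R)-3-[2,3-bis(TBS-oxy)-4-methoxy-5-(2-methylbut-3-en-2-yl)phenyl]-7-(TBS-oxy)-2,3-dihydro-4H-chromen-4-one, via enol tautomer 11 (not isolated)
Conditions: thiourea from 9-amino-9-deoxy-epi-quinine and 3,5-bis(trifluoromethyl)phenyl isothiocyanate (10 mol %), toluene, −40 °C
Reagents that add atoms: none
Why: Proposed new method: an organocatalytic enantioselective 6-endo oxa-Michael/protonation cascade in which the quinuclidine nitrogen deprotonates the chelated phenol, the phenoxide closes onto the unsubstituted enone terminus (O1–C2 bond, ring C) to give enolate 11 held by the thiourea N–H bonds, and the quinuclidinium N–H then delivers its proton to the Si face of C3 inside the chiral ion pair to set the (R) centre; the closest known reaction types are amine–thiourea-catalysed oxa-Michael cyclisations of 2'-hydroxychalcone-type substrates to flavanones and base-catalysed sulfa-Michael additions to α-substituted acrylates with enantioselective protonation, neither shown for α-aryl enones giving isoflavanones.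

**Step 8**
Reactants: 12 (3R)-3-[2,3-bis(TBS-oxy)-4-methoxy-5-(2-methylbut-3-en-2-yl)phenyl]-7-(TBS-oxy)-2,3-dihydro-4H-chromen-4-one
Product: 13 (3R)-3-[2,3-dihydroxy-4-methoxy-5-(2-methylbut-3-en-2-yl)phenyl]-7-hydroxy-2,3-dihydro-4H-chromen-4-one
Conditions: HF·pyridine, pyridine/THF, 0 → 25 °C
Reagents that add atoms: none
Why: Fluoride-mediated desilylation of the three aryl silyl ethers under weakly acidic, non-enolising conditions releases the triphenol without epimerising the α-aryl ketone centre or touching the alkene.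

**Compound list**
1 | 2,3,4-trihydroxybenzaldehyde | O=Cc1ccc(O)c(O)c1O | starting material
2 | 1-bromo-3-methylbut-2-ene (prenyl bromide) | CC(C)=CCBr | starting material
3 | 2,3-dihydroxy-4-[(3-methylbut-2-en-1-yl)oxy]benzaldehyde | O=Cc1ccc(OCC=C(C)C)c(O)c1O | intermediate
4 | 2,3-bis[(tert-butyldimethylsilyl)oxy]-4-[(3-methylbut-2-en-1-yl)oxy]benzaldehyde | O=Cc1ccc(OCC=C(C)C)c(O[Si](C)(C)C(C)(C)C)c1O[Si](C)(C)C(C)(C)C | intermediate
5 | 2,3-bis[(tert-butyldimethylsilyl)oxy]-4-hydroxy-5-(2-methylbut-3-en-2-yl)benzaldehyde (not isolated) | O=Cc1cc(C(C)(C)C=C)c(O)c(O[Si](C)(C)C(C)(C)C)c1O[Si](C)(C)C(C)(C)C | intermediate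
6 | 2,3-bis[(tert-butyldimethylsilyl)oxy]-4-methoxy-5-(2-methylbut-3-en-2-yl)benzaldehyde | O=Cc1cc(C(C)(C)C=C)c(OC)c(O[Si](C)(C)C(C)(C)C)c1O[Si](C)(C)C(C)(C)C | intermediate
7 | 1-ethynyl-2,3-bis[(tert-butyldimethylsilyl)oxy]-4-methoxy-5-(2-methylbut-3-en-2-yl)benzene | C#Cc1cc(C(C)(C)C=C)c(OC)c(O[Si](C)(C)C(C)(C)C)c1O[Si](C)(C)C(C)(C)C | intermediate
8 | 2,4-dihydroxybenzaldehyde | O=Cc1ccc(O)cc1O | starting material
9 | 4-[(tert-butyldimethylsilyl)oxy]-2-hydroxybenzaldehyde | O=Cc1ccc(O[Si](C)(C)C(C)(C)C)cc1O | intermediate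
10 | 2-{2,3-bis[(tert-butyldimethylsilyl)oxy]-4-methoxy-5-(2-methylbut-3-en-2-yl)phenyl}-1-{4-[(tert-butyldimethylsilyl)oxy]-2-hydroxyphenyl}prop-2-en-1-one | C=C(C(=O)c1ccc(O[Si](C)(C)C(C)(C)C)cc1O)c1cc(C(C)(C)C=C)c(OC)c(O[Si](C)(C)C(C)(C)C)c1O[Si](C)(C)C(C)(C)C | intermediate
11 | 3-{2,3-bis[(tert-butyldimethylsilyl)oxy]-4-methoxy-5-(2-methylbut-3-en-2-yl)phenyl}-7-[(tert-butyldimethylsilyl)oxy]-2H-chromen-4-ol (enol of 12, present as its ammonium enolate ion pair with the catalyst; not isolated) | OC1=C(c2cc(C(C)(C)C=C)c(OC)c(O[Si](C)(C)C(C)(C)C)c2O[Si](C)(C)C(C)(C)C)COc2cc(O[Si](C)(C)C(C)(C)C)ccc21 | intermediate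
12 | (3R)-3-{2,3-bis[(tert-butyldimethylsilyl)oxy]-4-methoxy-5-(2-methylbut-3-en-2-yl)phenyl}-7-[(tert-butyldimethylsilyl)oxy]-2,3-dihydro-4H-chromen-4-one | C=CC(C)(C)c1cc([C@@H]2COc3cc(O[Si](C)(C)C(C)(C)C)ccc3C2=O)c(O[Si](C)(C)C(C)(C)C)c(O[Si](C)(C)C(C)(C)C)c1OC | intermediate
13 | (3R)-3-[2,3-dihydroxy-4-methoxy-5-(2-methylbut-3-en-2-yl)phenyl]-7-hydroxy-2,3-dihydro-4H-chromen-4-one | C=CC(C)(C)c1cc([C@@H]2COc3cc(O)ccc3C2=O)c(O)c(O)c1OC | target

**Step count and risks**
Total steps: 8. Longest linear sequence: 7 (steps 1, 2, 3, 4, 6, 7, 8).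

Three steps most likely to fail:

- **Step 3 (Claisen rearrangement/methylation).** The ortho-(1,1-dimethylallyl)phenol 5 can undergo abnormal Claisen rearrangement or close to a dihydrobenzofuran, and silyl groups may scramble at 190 °C. The fallback installs the 1,1-dimethylallyl group by cross-coupling instead of a sigmatropic shift; it sets out from 1 and comes back at 6. Regioselective 4-O-methylation of 1 (MeI, Li2CO3, DMF) gives 2,3-dihydroxy-4-methoxybenzaldehyde F1. Silylation (TBSCl, imidazole) gives 2,3-bis[(tert-butyldimethylsilyl)oxy]-4-methoxybenzaldehyde F2. Bromination ortho to the methoxy group (NBS, MeCN) gives 5-bromo-2,3-bis[(tert-butyldimethylsilyl)oxy]-4-methoxybenzaldehyde F3. A ligand-controlled, branched-selective Suzuki–Miyaura coupling of F3 with 3-methylbut-2-enylboronic acid pinacol ester (Pd(OAc)2, bulky dialkylbiarylphosphine, K3PO4, THF/H2O) then gives 6.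

- **Step 6 (hydroacylation).** The branched regiochemistry is not assured for this ortho-silyloxy aryl alkyne, and the linear chalcone isomer may form. Enone 10 may also cyclise under the reaction conditions to racemic chromanone; this and any chalcone are removed by chromatography before step 7. The fallback builds the enone by vinyl-metal addition and oxidation; it sets out from 7 (with 9) and comes back at 10. Hydrostannation of 7 (Bu3SnH, PdCl2(PPh3)2, THF), which places tin on the internal carbon of ortho-substituted aryl alkynes, gives tributyl(1-{2,3-bis[(tert-butyldimethylsilyl)oxy]-4-methoxy-5-(2-methylbut-3-en-2-yl)phenyl}ethenyl)stannane F4. Tin–lithium exchange (n-BuLi, THF, −78 °C) and addition of the vinyllithium to the lithium phenoxide of 9 gives racemic 2-(2-{2,3-bis[(tert-butyldimethylsilyl)oxy]-4-methoxy-5-(2-methylbut-3-en-2-yl)phenyl}-1-hydroxyprop-2-en-1-yl)-5-[(tert-butyldimethylsilyl)oxy]phenol F5. MnO2 in CH2Cl2 oxidises this benzylic, allylic alcohol under neutral conditions to 10.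

- **Step 7 (the proposed new cascade).** Enantioselectivity of the proton transfer is unproven, the sense of induction must be confirmed (the quinidine-derived pseudoenantiomer would give the antipode), and the amine could slowly racemise 12. The fallback uses known chemistry; it sets out from 10 and comes back at 12. Cyclisation of 10 with catalytic Et3N gives racemic 3-{2,3-bis[(tert-butyldimethylsilyl)oxy]-4-methoxy-5-(2-methylbut-3-en-2-yl)phenyl}-7-[(tert-butyldimethylsilyl)oxy]-2,3-dihydro-4H-chromen-4-one F6. Asymmetric transfer hydrogenation under dynamic kinetic resolution (RuCl(p-cymene)(TsDPEN), enantiomer chosen to give the 3R series, HCO2H/Et3N) converts the base-labile racemate into the single cis alcohol (3R,4R)-3-{2,3-bis[(tert-butyldimethylsilyl)oxy]-4-methoxy-5-(2-methylbut-3-en-2-yl)phenyl}-7-[(tert-butyldimethylsilyl)oxy]-3,4-dihydro-2H-chromen-4-ol F7. Dess–Martin oxidation buffered with NaHCO3 restores the ketone without touching C3 and gives 12.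

**Further compounds**
F1 | step 3 | 2,3-dihydroxy-4-methoxybenzaldehyde | O=Cc1ccc(OC)c(O)c1O
F2 | step 3 | 2,3-bis[(tert-butyldimethylsilyl)oxy]-4-methoxybenzaldehyde | O=Cc1ccc(OC)c(O[Si](C)(C)C(C)(C)C)c1O[Si](C)(C)C(C)(C)C
F3 | step 3 | 5-bromo-2,3-bis[(tert-butyldimethylsilyl)oxy]-4-methoxybenzaldehyde | O=Cc1cc(Br)c(OC)c(O[Si](C)(C)C(C)(C)C)c1O[Si](C)(C)C(C)(C)C
F4 | step 6 | tributyl(1-{2,3-bis[(tert-butyldimethylsilyl)oxy]-4-methoxy-5-(2-methylbut-3-en-2-yl)phenyl}ethenyl)stannane | C=C(c1cc(C(C)(C)C=C)c(OC)c(O[Si](C)(C)C(C)(C)C)c1O[Si](C)(C)C(C)(C)C)[Sn](CCCC)(CCCC)CCCC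
F5 | step 6 | racemic 2-(2-{2,3-bis[(tert-butyldimethylsilyl)oxy]-4-methoxy-5-(2-methylbut-3-en-2-yl)phenyl}-1-hydroxyprop-2-en-1-yl)-5-[(tert-butyldimethylsilyl)oxy]phenol | C=C(C(O)c1ccc(O[Si](C)(C)C(C)(C)C)cc1O)c1cc(C(C)(C)C=C)c(OC)c(O[Si](C)(C)C(C)(C)C)c1O[Si](C)(C)C(C)(C)C
F6 | step 7 | racemic 3-{2,3-bis[(tert-butyldimethylsilyl)oxy]-4-methoxy-5-(2-methylbut-3-en-2-yl)phenyl}-7-[(tert-butyldimethylsilyl)oxy]-2,3-dihydro-4H-chromen-4-one | C=CC(C)(C)c1cc(C2COc3cc(O[Si](C)(C)C(C)(C)C)ccc3C2=O)c(O[Si](C)(C)C(C)(C)C)c(O[Si](C)(C)C(C)(C)C)c1OC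
F7 | step 7 | (3R,4R)-3-{2,3-bis[(tert-butyldimethylsilyl)oxy]-4-methoxy-5-(2-methylbut-3-en-2-yl)phenyl}-7-[(tert-butyldimethylsilyl)oxy]-3,4-dihydro-2H-chromen-4-ol | O[C@H]1c2ccc(O[Si](C)(C)C(C)(C)C)cc2OC[C@H]1c1cc(C(C)(C)C=C)c(OC)c(O[Si](C)(C)C(C)(C)C)c1O[Si](C)(C)C(C)(C)C
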